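Amounts first: I count one X for each J, with Q as a stage between them, since I read from the delta run that at 5.00 h Q (5.4%) and L (5.7%) stand level and then fall together.

| flask | L | X | remark | time |
|---|---|---|---|---|
| gamma | 0.10 M | 0.65 equiv (fed, over 2.0 min) | run made earlier |  |
| delta | 0.10 M | 2.6 equiv (fed, over 2.0 min) | run made earlier |  |
| zeta | 0.050 M | 1.3 equiv (fed, over 2.0 min) | run made earlier |  |
| flask | 0.10 M | 1.30 equiv (fed, over 2.0 min) |  | 30 h |

- gamma (time / h: J / %, Q / %, L / %): 2.00: 36.3, 0, 62.8; 6.00: 37.8, 0.3, 63.1; 10.0: 37.3, 0.7, 63.0; 15.0: 37.5, 0, 62.4; 20.0: 36.7, 0, 62.3; 30.0: 37.0, 0, 62.8; 40.0: 38.0, 0, 63.3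
- delta (time / h: J / %, Q / %, L / %): 5.00: 89.2, 5.4, 5.7; 10.0: 94.6, 3.6, 3.1; 15.0: 95.4, 2.7, 1.8; 20.0: 97.5, 1.4, 1.5; 25.0: 98.1, 1.3, 1.4; 30.0: 97.1, 1.2, 1.0; 40.0: 98.1, 1.8, 0.8
- zeta (time / h: J / %, Q / %, L / %): 3.00: 31.7, 1.0, 67.2; 10.0: 34.5, 0, 66.6; 15.0: 33.0, 0, 65.6; 25.0: 34.5, 0.3, 66.7; 40.0: 34.2, 0.3, 65.2

(each reading ± 0.5 percentage points)

1. at 30 h, what has stopped the reaction, if anything has (forward and back rates have come level / all of L has reacted / it is still moving / X has run out first)
2. J at 30 h, in percent of the L charged

- in percentages every species weighs as the L in it: one J counts as two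
- the numbers in the tables scatter by 0.5 percentage points (one standard deviation)
- the reaction counts as stopped when no species that holds the L changes by six tenths of a point or more over the second half of the time

The gamma and zeta runs each get 0.0650 M of X and stay flat with L left, so I take X as the limiting reagent. What share of it reaches J? With a mean J of 37.2%, gamma gives 0.286; with 33.6%, zeta gives less, 0.129.

How does that share follow L? The odds of X reaching J are 0.401 in gamma and 0.148 in zeta, at mean L (the mean of L charged and L left) of 0.0814 M and 0.0416 M, so from these two runs I read the odds as going with L to the power n = 1.48. I call σ, a selectivity factor, the odds at a mean L of 0.10 M: σ = 0.545.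

What does the flask give? Its J sets its own mean L, so I iterate. A trial J of 67.7% returns 59.3%; the mean of those two, 63.5%, returns 61.4%. I commit to 62.4%, flat like gamma.

The forecast gives 65%, more than my 62.4%, and "X has run out first": “the plateaus look like X exhausted rather than equilibrium”.

The flask gives 65.0% of J at 30 h, with 0% of its X left, and X has run out first.

    L + X → Q, rate k1*[L]^1.5*[X] (k = 0.0190 M⁻¹·⁵ s⁻¹)
    X → D (k = 0.00120 s⁻¹)
    L + Q → J (k = 0.00870 M⁻¹ s⁻¹)

Put through the same odds, the flask's J stands for σ = 0.597. In this flask, X at 1.17 equiv or 1.44 equiv moves J by 5 points. For a neighbour flask with 0.060 M of L and the same 1.30 equiv of X, σ and zeta's J as the trial give 42.3%; the computed J there is 41.0%.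

(The readings stem from a simulated flask with constants of no real substance.)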